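**Retrosynthetic overview**
1. The arylmethyl arm at C4 is traced back to a lactone carbonyl (lactol + aryl Grignard reagent, then hydrogenolysis), which reduces the target to the cis-fused bicyclic lactone 8 (oxolane fused to a γ-lactone) carrying all three stereocentres.
2. Key disconnection: the oxolane bond O1–C2. In the precursor, C2 is bonded to C4 instead, as the third bond of a cyclopropane (C2, C3, C4), and O1–C5 hangs on C4 as a hydroxymethyl group; a C–C bond is cleaved as the C–O bond forms.
3. Enabling feature: C2 is benzylic to the electron-rich 3,4,5-trimethoxyphenyl ring (donor) and C4 carries the future benzylic carbon of the arm, kept as an ester (acceptor). The C2–C4 bond is therefore a donor–acceptor cyclopropane bond, and the cis relation of the C3 hydroxymethyl group to that ester carbon lets a lactone lock C4.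
4. The cyclopropane comes from 3,4,5-trimethoxycinnamaldehyde and dimethyl bromomalonate by organocatalytic Michael-initiated ring closure (sets C3 and the absolute configuration), followed by chemoselective borohydride reduction.
5. Ring order: cyclopropane (step 1), transient lactone (step 2), oxolane then lactone (step 3), lactone opened again (steps 4 and 5).

Key step: step 3

Remark: the oxolane locants O1, C2 (aryl), C3 (CH2OH), C4 (arylmethyl) and C5 of the target are used for the corresponding atoms of all precursors; the target is read as the (2S,3R,4R) isomer (2,3-trans, 3,4-cis).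

Step 1
Reactants: 1 (E)-3-(3,4,5-trimethoxyphenyl)prop-2-enal; 2 dimethyl 2-bromopropanedioate
Product: 3 dimethyl (2R,3S)-2-formyl-3-(3,4,5-trimethoxyphenyl)cyclopropane-1,1-dicarboxylate
Conditions: (S)-2-[diphenyl(trimethylsilyloxy)methyl]pyrrolidine (20 mol %), 2,6-lutidine (1.1 equiv), CH2Cl2, 0 °C to rt
Reagents that add atoms: none
Why: Iminium activation of 1 by the (S)-prolinol silyl ether should direct the bromomalonate to the β-carbon on the face away from the diphenyl(silyloxy)methyl group, and the enamine then closes the three-membered ring by 3-exo-tet displacement of bromide (organocatalytic Michael-initiated ring closure), setting the aryl-bearing carbon as S and, trans to it, the formyl-bearing carbon (the later C3) as R.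

Step 2
Reactants: 3 dimethyl (2R,3S)-2-formyl-3-(3,4,5-trimethoxyphenyl)cyclopropane-1,1-dicarboxylate
Product: 6 methyl (1R,2R,3S)-1,2-bis(hydroxymethyl)-3-(3,4,5-trimethoxyphenyl)cyclopropane-1-carboxylate, via hydroxy diester 4 (not isolated), via lactone ester 5 (not isolated)
Conditions: NaBH4 (3 equiv), MeOH–THF (1:4), 0 °C to rt; aq. NH4Cl
Reagents that add atoms: none
Why: Hydride reduces the aldehyde, the alkoxide closes onto the cis ester to give the strained malonate-type lactone 5, and borohydride should then reduce this lactone carbonyl in preference to the remaining hindered cyclopropyl ester (chemoselective borohydride reduction of an activated lactone), with no stereocentre touched.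

Step 3
Reactants: 6 methyl (1R,2R,3S)-1,2-bis(hydroxymethyl)-3-(3,4,5-trimethoxyphenyl)cyclopropane-1-carboxylate
Product: 8 (1R,5R,6S)-6-(3,4,5-trimethoxyphenyl)-3,7-dioxabicyclo[3.3.0]octan-2-one, via oxolane hydroxy ester 7 (not isolated)
Conditions: Sc(OTf)3 (10 mol %), CH2Cl2–(CF3)2CHOH (4:1), 0 °C to rt; then evaporation, DBU (0.3 equiv), PhMe, 60 °C
Reagents that add atoms: none
Why: Proposed new method: Sc(OTf)3 is expected to chelate the ester carbonyl and the geminal hydroxymethyl oxygen of 6, so that the cyclopropane bond C2–C4 heterolyses to a contact ion pair (3,4,5-trimethoxybenzyl cation at C2, scandium ester enolate at C4) and the primary hydroxyl on the enolate carbon captures the cation; this is an alcohol-level analogue of the Cloke–Wilson rearrangement and of the acid-induced ring-opening lactonisation of 2-arylcyclopropane-1,1-dicarboxylates, the closest known reaction types. The oxolane closes by five-membered C–O bond formation between O1 and the benzylic cation (a net shift of C2 from C4 to O1; closure by the other hydroxymethyl group would give an oxetane, and the ester oxygen is held back as the metal enolate), and the lactone ring then closes by 5-exo-trig acyl substitution in the cis hydroxy ester 7. C3 is not touched and keeps the configuration set in step 1. C2 should be re-formed trans to the C3 hydroxymethyl arm, because O1 enters on the face just vacated by the enolate carbon (front-side collapse of the ion pair) and because this is also the less crowded closure. C4 is fixed as R by the cis ring fusion, since only the ester epimer cis to the C3 hydroxymethyl group can lactonise and DBU equilibrates the other epimer through its enolate. The step needs ionisation at the benzylic cyclopropane bond only (secured by the electron-rich aryl donor opposite the chelated ester) and 2,3-trans selectivity (secured as above, the acid stage being stopped before the product can re-ionise).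

Step 4
Reactants: 8 (1R,5R,6S)-6-(3,4,5-trimethoxyphenyl)-3,7-dioxabicyclo[3.3.0]octan-2-one
Product: 9 (1R,5R,6S)-6-(3,4,5-trimethoxyphenyl)-3,7-dioxabicyclo[3.3.0]octan-2-ol (both anomers)
Conditions: iBu2AlH (1.1 equiv), CH2Cl2, −78 °C; aq. KNaC4H4O6
Reagents that add atoms: none
Why: Reduction of a γ-lactone with iBu2AlH stops at the aluminium-bound hemiacetal at −78 °C (partial lactone reduction to the lactol); the oxolane and its three stereocentres are not involved, and the new anomeric centre is lost in step 5.

Step 5
Reactants: 9 (1R,5R,6S)-6-(3,4,5-trimethoxyphenyl)-3,7-dioxabicyclo[3.3.0]octan-2-ol; 10 1-(benzyloxy)-4-bromo-2-methoxybenzene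
Product: 12 [4-(benzyloxy)-3-methoxyphenyl][(3R,4R,5S)-4-(hydroxymethyl)-5-(3,4,5-trimethoxyphenyl)oxolan-3-yl]methanol (both epimers at the carbinol carbon), via aryl Grignard reagent 11 (not isolated)
Conditions: 10, Mg turnings, THF, rt (3 equiv of 11); then 9, THF, 0 °C to rt; aq. NH4Cl
Reagents that add atoms: none
Why: The lactol is deprotonated and opens to its hydroxy aldehyde, to which the aryl Grignard reagent adds (Grignard addition to a masked aldehyde); the carbinol centre forms without control, which does not matter because its oxygen is removed in step 6.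

Step 6
Reactants: 12 [4-(benzyloxy)-3-methoxyphenyl][(3R,4R,5S)-4-(hydroxymethyl)-5-(3,4,5-trimethoxyphenyl)oxolan-3-yl]methanol
Product: 14 [(2S,3R,4R)-4-[(4-hydroxy-3-methoxyphenyl)methyl]-2-(3,4,5-trimethoxyphenyl)oxolan-3-yl]methanol, via phenolic triol 13 (not isolated)
Conditions: H2 (1 atm), Pd/C (10 wt % Pd), EtOH, rt
Reagents that add atoms: none
Why: Hydrogenolysis should first remove the O-benzyl group and then cleave the para-hydroxybenzylic secondary C–OH bond (benzylic C–O hydrogenolysis), while the cyclic benzylic ether on the non-phenolic trimethoxyphenyl ring is expected to react much more slowly; no oxolane stereocentre is touched.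

**Compound list**
1 | (E)-3-(3,4,5-trimethoxyphenyl)prop-2-enal | COc1cc(/C=C/C=O)cc(OC)c1OC | starting material
2 | dimethyl 2-bromopropanedioate | COC(=O)C(Br)C(=O)OC | starting material
3 | dimethyl (2R,3S)-2-formyl-3-(3,4,5-trimethoxyphenyl)cyclopropane-1,1-dicarboxylate | O=C[C@@H]1[C@@H](c2cc(OC)c(OC)c(OC)c2)C1(C(=O)OC)C(=O)OC | intermediate
4 | dimethyl (2R,3S)-2-(hydroxymethyl)-3-(3,4,5-trimethoxyphenyl)cyclopropane-1,1-dicarboxylate (not isolated) | OC[C@@H]1[C@@H](c2cc(OC)c(OC)c(OC)c2)C1(C(=O)OC)C(=O)OC | intermediate
5 | methyl (1S,5R,6S)-2-oxo-6-(3,4,5-trimethoxyphenyl)-3-oxabicyclo[3.1.0]hexane-1-carboxylate (not isolated) | O=C1OC[C@@H]2[C@@H](c3cc(OC)c(OC)c(OC)c3)[C@]12C(=O)OC | intermediate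
6 | methyl (1R,2R,3S)-1,2-bis(hydroxymethyl)-3-(3,4,5-trimethoxyphenyl)cyclopropane-1-carboxylate | OC[C@@H]1[C@@H](c2cc(OC)c(OC)c(OC)c2)[C@@]1(CO)C(=O)OC | intermediate
7 | methyl (3R,4R,5S)-4-(hydroxymethyl)-5-(3,4,5-trimethoxyphenyl)oxolane-3-carboxylate (not isolated) | COC(=O)[C@H]1CO[C@H](c2cc(OC)c(OC)c(OC)c2)[C@H]1CO | intermediate
8 | (1R,5R,6S)-6-(3,4,5-trimethoxyphenyl)-3,7-dioxabicyclo[3.3.0]octan-2-one | O=C1OC[C@H]2[C@@H]1CO[C@@H]2c1cc(OC)c(OC)c(OC)c1 | intermediate
9 | (1R,5R,6S)-6-(3,4,5-trimethoxyphenyl)-3,7-dioxabicyclo[3.3.0]octan-2-ol (both anomers) | OC1OC[C@H]2[C@@H]1CO[C@@H]2c1cc(OC)c(OC)c(OC)c1 | intermediate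
10 | 1-(benzyloxy)-4-bromo-2-methoxybenzene | COc1cc(Br)ccc1OCc1ccccc1 | starting material
11 | [4-(benzyloxy)-3-methoxyphenyl]magnesium bromide (not isolated) | COc1cc([Mg]Br)ccc1OCc1ccccc1 | intermediate
12 | [4-(benzyloxy)-3-methoxyphenyl][(3R,4R,5S)-4-(hydroxymethyl)-5-(3,4,5-trimethoxyphenyl)oxolan-3-yl]methanol (both carbinol epimers) | OC(c1ccc(OCc2ccccc2)c(OC)c1)[C@H]1CO[C@H](c2cc(OC)c(OC)c(OC)c2)[C@H]1CO | intermediate
13 | (4-hydroxy-3-methoxyphenyl)[(3R,4R,5S)-4-(hydroxymethyl)-5-(3,4,5-trimethoxyphenyl)oxolan-3-yl]methanol (both carbinol epimers, not isolated) | OC(c1ccc(O)c(OC)c1)[C@H]1CO[C@H](c2cc(OC)c(OC)c(OC)c2)[C@H]1CO | intermediate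
14 | [(2S,3R,4R)-4-[(4-hydroxy-3-methoxyphenyl)methyl]-2-(3,4,5-trimethoxyphenyl)oxolan-3-yl]methanol | COc1cc(C[C@H]2CO[C@H](c3cc(OC)c(OC)c(OC)c3)[C@H]2CO)ccc1O | target

**Step count and risks**
Total step count: 6. Longest linear sequence: 6 steps (1 to 14).

Step 3 (most likely to fail). The single ester acceptor may not polarise the cyclopropane enough for heterolysis. The free hydroxymethyl group at C3 may ionise in a cyclopropylcarbinyl manner, the ester oxygen may capture the cation in place of the hydroxyl, or re-ionisation may erode the 2,3-trans relation. The fallback uses known chemistry and moves the ring closure to the aldehyde oxidation level; it sets out from 6 and comes back at 8. The less hindered hydroxymethyl group on the CH carbon of 6 is silylated (tBuMe2SiCl, imidazole, CH2Cl2, −20 °C) to give the mono-silyl ether F1. The remaining neopentyl-type alcohol is oxidised with Dess–Martin periodinane to the formyl ester F2, a doubly activated cyclopropane. Yb(OTf)3 in 1,2-dichloroethane at 60 °C should then effect a Cloke–Wilson rearrangement, the formyl oxygen closing on the benzylic carbon, to give the 4,5-dihydrofuran-3-carboxylate F3. Hydrogenation of the enol ether (H2, Rh/Al2O3, EtOAc) gives the silylated oxolane ester F4. Bu4NF in THF removes the silyl group, and the basic fluoride equilibrates the ester so that the cis hydroxy ester lactonises to 8.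

Step 6. Hydrogenolysis of the benzylic carbinol may stall under neutral conditions, and forcing it (acid, longer time) may open the oxolane at the C2–O1 bond. The fallback forms the CH2–aryl bond without any benzylic oxygen; it sets out from 9 and comes back at 14, bypassing steps 5 and 6. Condensation of 9 with 4-methylbenzenesulfonohydrazide (MeOH, rt) gives the open-chain N-tosylhydrazone F5. Heating F5 with (4-hydroxy-3-methoxyphenyl)boronic acid and K2CO3 in 1,4-dioxane at 110 °C (metal-free reductive coupling of a tosylhydrazone with an arylboronic acid: diazoalkane formation, boron-to-carbon aryl shift, protodeboronation) should give 14 directly.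

Step 1. Conjugate addition to the electron-rich iminium ion may be slow, and the amine may open the activated formyl cyclopropane, lowering conversion and enantiomeric purity. The fallback builds the cyclopropane by intramolecular carbene transfer; it sets out from 1 and comes back at 5, which is then isolated and reduced to 6 under the conditions of step 2. Reduction of 1 (NaBH4, CeCl3·7H2O, MeOH) gives the cinnamyl alcohol F6. Acylation with methyl 3-chloro-3-oxopropanoate (pyridine, CH2Cl2) gives the mixed malonate F7. Diazo transfer (4-acetamidobenzenesulfonyl azide, Et3N, MeCN) gives the diazomalonate F8. Intramolecular cyclopropanation with the monovalent copper salt [Cu(MeCN)4]PF6 and 2,2'-(propane-2,2-diyl)bis(4-tert-butyl-4,5-dihydrooxazole), in the enantiomeric form that delivers the (1S,5R,6S) series, should give 5 with the aryl group exo, as fixed by the E-alkene.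

**Further compounds**
F1 | step 3 | methyl (1R,2R,3S)-2-{[(tert-butyldimethylsilyl)oxy]methyl}-1-(hydroxymethyl)-3-(3,4,5-trimethoxyphenyl)cyclopropane-1-carboxylate | CC(C)(C)[Si](C)(C)OC[C@@H]1[C@@H](c2cc(OC)c(OC)c(OC)c2)[C@@]1(CO)C(=O)OC
F2 | step 3 | methyl (1R,2R,3S)-2-{[(tert-butyldimethylsilyl)oxy]methyl}-1-formyl-3-(3,4,5-trimethoxyphenyl)cyclopropane-1-carboxylate | CC(C)(C)[Si](C)(C)OC[C@@H]1[C@@H](c2cc(OC)c(OC)c(OC)c2)[C@@]1(C=O)C(=O)OC
F3 | step 3 | methyl (4R,5S)-4-{[(tert-butyldimethylsilyl)oxy]methyl}-5-(3,4,5-trimethoxyphenyl)-4,5-dihydrofuran-3-carboxylate | COC(=O)C1=CO[C@H](c2cc(OC)c(OC)c(OC)c2)[C@H]1CO[Si](C)(C)C(C)(C)C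
F4 | step 3 | methyl (3R,4R,5S)-4-{[(tert-butyldimethylsilyl)oxy]methyl}-5-(3,4,5-trimethoxyphenyl)oxolane-3-carboxylate | COC(=O)[C@H]1CO[C@H](c2cc(OC)c(OC)c(OC)c2)[C@H]1CO[Si](C)(C)C(C)(C)C
F5 | step 6 | N'-[(E)-{(3S,4R,5S)-4-(hydroxymethyl)-5-(3,4,5-trimethoxyphenyl)oxolan-3-yl}methylidene]-4-methylbenzenesulfonohydrazide | Cc1ccc(cc1)S(=O)(=O)N/N=C/[C@H]1CO[C@H](c2cc(OC)c(OC)c(OC)c2)[C@H]1CO
F6 | step 1 | (E)-3-(3,4,5-trimethoxyphenyl)prop-2-en-1-ol | COc1cc(/C=C/CO)cc(OC)c1OC
F7 | step 1 | methyl (2E)-3-(3,4,5-trimethoxyphenyl)prop-2-en-1-yl propanedioate | COC(=O)CC(=O)OC/C=C/c1cc(OC)c(OC)c(OC)c1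
F8 | step 1 | methyl (2E)-3-(3,4,5-trimethoxyphenyl)prop-2-en-1-yl 2-diazopropanedioate | COC(=O)C(=[N+]=[N-])C(=O)OC/C=C/c1cc(OC)c(OC)c(OC)c1
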